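**Retrosynthetic overview**

1. Late stage: target ⇐ peracid epoxidation of C1=C10 ⇐ Yamaguchi angeloylation of O6 ⇐ hydroxyl-directed epoxidation of C4=C5 ⇐ 6α-hydroxygermacra-1(10),4,11(13)-trien-12,8α-olide; the exocyclic methylene C13 comes from formaldehyde by Horner–Wadsworth–Emmons olefination of an α-phosphono lactone.
2. Key disconnection: C7–C8 and C11–C12 are made together from an acyclic chain; the ten-membered carbocycle closes first (radical conjugate addition of C8 to C7), the γ-lactone second (acyl substitution at C12 by the C11 carbanion).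
3. Enabling feature: in the lactone ring O8 already joins C8 to the carbonyl carbon C12. The precursor therefore carries C8 as an α-(methoxycarbonyloxy) carboxylic acid (a C8 radical after loss of CO2, with C12 as acyl donor on O8) next to a C7=C11 alkenylphosphonate; the (E,E)-1(10),4-diene of the chain pre-organises the ring.
4. Carbon sources: geranyl acetate (C1–C6, C9, C10, C14, C15), glycolic acid acetonide (C8 and the traceless CO2H), ethynylsilane (C7, C11), ClCO2Me (C12), HCHO (C13), angelic acid.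

Key step: step 12

Remark: germacrane numbering (C1–C15) is used for the atoms throughout; C8 is introduced racemic in step 3 and is carried as a mixture of epimers until step 12, where it becomes a planar radical.

**Route**

Step 1
Reactants: 1 geranyl acetate
Product: 2 (2E,6E)-8-hydroxy-3,7-dimethylocta-2,6-dien-1-yl acetate
Conditions: SeO2 (cat.), t-BuOOH, salicylic acid (cat.), CH2Cl2, rt
Reagents that add atoms: tert-butyl hydroperoxide, CC(C)(C)OO
Why: Selenium dioxide-catalysed allylic (Riley) oxidation is selective for the (E)-methyl group of the terminal trisubstituted alkene and gives the (E)-allylic alcohol whose carbon becomes C9.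

Step 2
Reactants: 2 (2E,6E)-8-hydroxy-3,7-dimethylocta-2,6-dien-1-yl acetate
Product: 3 (2E,6E)-8-bromo-3,7-dimethylocta-2,6-dien-1-yl acetate
Conditions: CBr4, PPh3, CH2Cl2, 0 °C
Reagents that add atoms: carbon tetrabromide, BrC(Br)(Br)Br
Why: Appel bromination turns the primary allylic alcohol into the bromide under neutral conditions without allylic transposition.

Step 3
Reactants: 3 (2E,6E)-8-bromo-3,7-dimethylocta-2,6-dien-1-yl acetate; 4 2,2-dimethyl-1,3-dioxolan-4-one
Product: 5 (2E,6E)-8-(2,2-dimethyl-5-oxo-1,3-dioxolan-4-yl)-3,7-dimethylocta-2,6-dien-1-yl acetate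
Conditions: LiN(SiMe3)2, THF, −78 °C
Reagents that add atoms: none
Why: Alkylation of the lithium enolate of the glycolic acid acetonide by the reactive allylic bromide forms the C8–C9 bond; the new centre C8 is left racemic because step 12 erases it.

Step 4
Reactants: 5 (2E,6E)-8-(2,2-dimethyl-5-oxo-1,3-dioxolan-4-yl)-3,7-dimethylocta-2,6-dien-1-yl acetate
Product: 6 allyl (4E,8E)-2,10-dihydroxy-4,8-dimethyldeca-4,8-dienoate
Conditions: K2CO3 (0.3 equiv), allyl alcohol, 0 °C to rt
Reagents that add atoms: allyl alcohol, C=CCO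
Why: Carbonate-catalysed transesterification opens the dioxolanone to the allyl α-hydroxy ester (acetone is released) and removes the acetate in the same operation.

Step 5
Reactants: 6 allyl (4E,8E)-2,10-dihydroxy-4,8-dimethyldeca-4,8-dienoate
Product: 7 allyl (4E,8E)-2-hydroxy-4,8-dimethyl-10-oxodeca-4,8-dienoate
Conditions: MnO2 (excess), CH2Cl2, rt
Reagents that add atoms: none
Why: MnO2 oxidises only the primary allylic alcohol to the (E)-enal and leaves the secondary α-hydroxy ester untouched.

Step 6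
Reactants: 7 allyl (4E,8E)-2-hydroxy-4,8-dimethyl-10-oxodeca-4,8-dienoate
Product: 8 allyl (4E,8E)-2-[(methoxycarbonyl)oxy]-4,8-dimethyl-10-oxodeca-4,8-dienoate
Conditions: ClCO2Me, pyridine, DMAP (cat.), CH2Cl2, 0 °C
Reagents that add atoms: methyl chloroformate, COC(Cl)=O
Why: O-Acylation with the chloroformate places on O8 the carbonate carbon that becomes the lactone carbonyl C12.

Step 7
Reactants: 8 allyl (4E,8E)-2-[(methoxycarbonyl)oxy]-4,8-dimethyl-10-oxodeca-4,8-dienoate; 9 ethynyltrimethylsilane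
Product: 10 allyl (4E,8E,10R)-10-hydroxy-2-[(methoxycarbonyl)oxy]-4,8-dimethyl-12-(trimethylsilyl)dodeca-4,8-dien-11-ynoate
Conditions: Me2Zn, (S,S)-ProPhenol (20 mol %), Ph3PO (40 mol %), toluene, 4 °C; aq. NH4Cl
Reagents that add atoms: none
Why: Zinc–ProPhenol-catalysed asymmetric alkynylation of the enal (1,2-addition) sets the C6 carbinol; delivery to the Si face is required for the (R)-alcohol, and the antipodal ligand is used if a test run shows the opposite sense.

Step 8
Reactants: 10 allyl (4E,8E,10R)-10-hydroxy-2-[(methoxycarbonyl)oxy]-4,8-dimethyl-12-(trimethylsilyl)dodeca-4,8-dien-11-ynoate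
Product: 11 allyl (4E,8E,10R)-10-hydroxy-2-[(methoxycarbonyl)oxy]-4,8-dimethyldodeca-4,8-dien-11-ynoate
Conditions: TBAF, AcOH, THF, 0 °C
Reagents that add atoms: none
Why: Buffered fluoride cleaves the alkynyl C–Si bond (protodesilylation) without touching the carbonate or the allyl ester.

Step 9
Reactants: 11 allyl (4E,8E,10R)-10-hydroxy-2-[(methoxycarbonyl)oxy]-4,8-dimethyldodeca-4,8-dien-11-ynoate
Product: 12 allyl (4E,8E,10R)-10-[(tert-butyldimethylsilyl)oxy]-2-[(methoxycarbonyl)oxy]-4,8-dimethyldodeca-4,8-dien-11-ynoate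
Conditions: TBSOTf, 2,6-lutidine, CH2Cl2, −78 °C
Reagents that add atoms: tert-butyldimethylsilyl triflate, CC(C)(C)[Si](C)(C)OS(=O)(=O)C(F)(F)F
Why: Silylation protects O6 as an ether that offers neither an acidic proton nor an acyl group to the carbanion of step 12.

Step 10
Reactants: 12 allyl (4E,8E,10R)-10-[(tert-butyldimethylsilyl)oxy]-2-[(methoxycarbonyl)oxy]-4,8-dimethyldodeca-4,8-dien-11-ynoate; 13 4,4,5,5-tetramethyl-1,3,2-dioxaphospholane 2-oxide
Product: 14 allyl (4E,8E,10R,11E)-10-[(tert-butyldimethylsilyl)oxy]-2-[(methoxycarbonyl)oxy]-4,8-dimethyl-12-(4,4,5,5-tetramethyl-2-oxido-1,3,2-dioxaphospholan-2-yl)dodeca-4,8,11-trienoate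
Conditions: RhCl(PPh3)3 (3 mol %), acetone, rt
Reagents that add atoms: none
Why: Rhodium-catalysed hydrophosphorylation of the terminal alkyne is a syn, anti-Markovnikov addition and should give only the (E)-alkenylphosphonate, the radical acceptor and later olefination handle.

Step 11
Reactants: 14 allyl (4E,8E,10R,11E)-10-[(tert-butyldimethylsilyl)oxy]-2-[(methoxycarbonyl)oxy]-4,8-dimethyl-12-(4,4,5,5-tetramethyl-2-oxido-1,3,2-dioxaphospholan-2-yl)dodeca-4,8,11-trienoate
Product: 15 (4E,8E,10R,11E)-10-[(tert-butyldimethylsilyl)oxy]-2-[(methoxycarbonyl)oxy]-4,8-dimethyl-12-(4,4,5,5-tetramethyl-2-oxido-1,3,2-dioxaphospholan-2-yl)dodeca-4,8,11-trienoic acid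
Conditions: Pd(PPh3)4 (5 mol %), 4-MeC6H4SO2Na, THF/MeOH, rt; pH 4 buffer
Reagents that add atoms: none
Why: Tsuji–Trost deallylation: zerovalent palladium ionises only the allyl ester and the sulfinate captures the allyl group, which frees the acid without base or acid that would harm the carbonate or the silyl ether.

Step 12
Reactants: 15 (4E,8E,10R,11E)-10-[(tert-butyldimethylsilyl)oxy]-2-[(methoxycarbonyl)oxy]-4,8-dimethyl-12-(4,4,5,5-tetramethyl-2-oxido-1,3,2-dioxaphospholan-2-yl)dodeca-4,8,11-trienoic acid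
Product: 17 6α-(tert-butyldimethylsilyloxy)-11-(4,4,5,5-tetramethyl-2-oxido-1,3,2-dioxaphospholan-2-yl)germacra-1(10)E,4E-dien-12,8α-olide (7αH,8βH; C11 epimers), via caesium phosphonate carbanion 16 (not isolated)
Conditions: Cs2CO3 (0.5 equiv), 4 Å MS; Ir[dF(CF3)ppy]2(dtbbpy)PF6 (2 mol %), DMSO (2 mM), 450 nm LEDs, 30 °C; aq. NH4Cl
Reagents that add atoms: none
Why: Proposed new method: the photoexcited iridium complex oxidises the caesium carboxylate, loss of CO2 gives the α-(carbonate-oxy) C8 radical, and this adds to C7, the β-carbon of the alkenylphosphonate (10-exo-trig, closing the carbocycle); the α-phosphonyl C11 radical is then reduced by the reduced photocatalyst to carbanion 16, which attacks the carbonate carbonyl C12 (5-exo-trig acyl substitution, loss of methoxide) and closes the γ-lactone. The closest known reactions are the photoredox decarboxylative Giese addition of α-oxy acids, its macrocyclising variant, radical–polar crossover annulations and the acylation of phosphonate carbanions by carbonates. C7 is set by C6 because the radical attacks anti to the C6–O bond (Felkin-type, allylic hydrogen eclipsing the alkene), and C8 follows from a crown-like chair–chair transition state of the (E,E)-cyclodeca-1,5-diene in which the silyloxy, phosphonoalkyl and carbonate groups are pseudo-equatorial, so H6, H7 and H8 end trans-diaxial and the lactone is trans-fused; C11 is not controlled and is erased in step 13. The step needs attack on C7 rather than on the two trisubstituted alkenes: the nucleophilic radical is polarity-matched only with the phosphonate-activated alkene, and smaller rings through C4=C5 would have to contain the (E)-C1=C10 bond. It also needs acylation to outrun protonation, which the dry aprotic caesium salt secures, and the redox-neutral cycle cannot turn over before C–C bond formation because the C8 radical is not reducible by the reduced catalyst.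

Step 13
Reactants: 17 6α-(tert-butyldimethylsilyloxy)-11-(4,4,5,5-tetramethyl-2-oxido-1,3,2-dioxaphospholan-2-yl)germacra-1(10)E,4E-dien-12,8α-olide
Product: 18 6α-(tert-butyldimethylsilyloxy)germacra-1(10)E,4E,11(13)-trien-12,8α-olide
Conditions: 37% aq. HCHO, K2CO3, THF, 0 °C to rt
Reagents that add atoms: formaldehyde, C=O
Why: Horner–Wadsworth–Emmons olefination of the phosphonate-stabilised lactone enolate with formaldehyde forms the exocyclic C11=C13 bond and removes phosphorus together with the uncontrolled C11 centre.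

Step 14
Reactants: 18 6α-(tert-butyldimethylsilyloxy)germacra-1(10)E,4E,11(13)-trien-12,8α-olide
Product: 19 6α-hydroxygermacra-1(10)E,4E,11(13)-trien-12,8α-olide
Conditions: HF·pyridine, pyridine, THF, 0 °C to rt
Reagents that add atoms: none
Why: Fluoride-mediated desilylation frees the 6α-hydroxyl under conditions that do not add to the α-methylene lactone.

Step 15
Reactants: 19 6α-hydroxygermacra-1(10)E,4E,11(13)-trien-12,8α-olide
Product: 20 4α,5β-epoxy-6α-hydroxygermacra-1(10)E,11(13)-dien-12,8α-olide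
Conditions: VO(acac)2 (5 mol %), t-BuOOH, CH2Cl2, 0 °C
Reagents that add atoms: tert-butyl hydroperoxide, CC(C)(C)OO
Why: Vanadium-catalysed hydroxyl-directed epoxidation acts only on the allylic C4=C5 alkene and delivers oxygen to the outer face on which the pseudo-equatorial 6α-hydroxyl lies, which should give the 4α,5β-epoxide (threo to O6).

Step 16
Reactants: 20 4α,5β-epoxy-6α-hydroxygermacra-1(10)E,11(13)-dien-12,8α-olide; 21 angelic acid
Product: 23 6α-angeloyloxy-4α,5β-epoxygermacra-1(10)E,11(13)-dien-12,8α-olide, via angelic 2,4,6-trichlorobenzoic anhydride 22 (not isolated)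
Conditions: 2,4,6-Cl3C6H2COCl, Et3N, toluene, rt; then 20, 75 °C
Reagents that add atoms: none
Why: Yamaguchi esterification through the mixed anhydride, run without nucleophilic catalyst, acylates the hindered secondary alcohol while keeping the (Z)-geometry of the angelate.

Step 17
Reactants: 23 6α-angeloyloxy-4α,5β-epoxygermacra-1(10)E,11(13)-dien-12,8α-olide
Product: 24 6α-angeloyloxy-1β,10α;4α,5β-diepoxygermacr-11(13)-en-12,8α-olide (CNP0145353.1)
Conditions: mCPBA, NaHCO3, CH2Cl2, 0 °C
Reagents that add atoms: 3-chloroperbenzoic acid, OOC(=O)c1cccc(Cl)c1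
Why: Prilezhaev epoxidation takes place at the only remaining electron-rich alkene, C1=C10, from its exposed outer face to give the 1β,10α-epoxide, while the α-methylene lactone and the angelate are electron-poor and should not react.

**Compound list**

1 | geranyl acetate | CC(C)=CCC/C(C)=C/COC(C)=O | starting material
2 | (2E,6E)-8-hydroxy-3,7-dimethylocta-2,6-dien-1-yl acetate | OC/C(C)=C/CC/C(C)=C/COC(C)=O | intermediate
3 | (2E,6E)-8-bromo-3,7-dimethylocta-2,6-dien-1-yl acetate | BrC/C(C)=C/CC/C(C)=C/COC(C)=O | intermediate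
4 | 2,2-dimethyl-1,3-dioxolan-4-one | CC1(C)OCC(=O)O1 | starting material
5 | (2E,6E)-8-(2,2-dimethyl-5-oxo-1,3-dioxolan-4-yl)-3,7-dimethylocta-2,6-dien-1-yl acetate (racemic at C8) | O=C1OC(C)(C)OC1C/C(C)=C/CC/C(C)=C/COC(C)=O | intermediate
6 | allyl (4E,8E)-2,10-dihydroxy-4,8-dimethyldeca-4,8-dienoate | C=CCOC(=O)C(O)C/C(C)=C/CC/C(C)=C/CO | intermediate
7 | allyl (4E,8E)-2-hydroxy-4,8-dimethyl-10-oxodeca-4,8-dienoate | C=CCOC(=O)C(O)C/C(C)=C/CC/C(C)=C/C=O | intermediate
8 | allyl (4E,8E)-2-[(methoxycarbonyl)oxy]-4,8-dimethyl-10-oxodeca-4,8-dienoate | C=CCOC(=O)C(OC(=O)OC)C/C(C)=C/CC/C(C)=C/C=O | intermediate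
9 | ethynyltrimethylsilane | C#C[Si](C)(C)C | starting material
10 | allyl (4E,8E,10R)-10-hydroxy-2-[(methoxycarbonyl)oxy]-4,8-dimethyl-12-(trimethylsilyl)dodeca-4,8-dien-11-ynoate | C=CCOC(=O)C(OC(=O)OC)C/C(C)=C/CC/C(C)=C/[C@@H](O)C#C[Si](C)(C)C | intermediate
11 | allyl (4E,8E,10R)-10-hydroxy-2-[(methoxycarbonyl)oxy]-4,8-dimethyldodeca-4,8-dien-11-ynoate | C=CCOC(=O)C(OC(=O)OC)C/C(C)=C/CC/C(C)=C/[C@@H](O)C#C | intermediate
12 | allyl (4E,8E,10R)-10-[(tert-butyldimethylsilyl)oxy]-2-[(methoxycarbonyl)oxy]-4,8-dimethyldodeca-4,8-dien-11-ynoate | C=CCOC(=O)C(OC(=O)OC)C/C(C)=C/CC/C(C)=C/[C@@H](O[Si](C)(C)C(C)(C)C)C#C | intermediate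
13 | 4,4,5,5-tetramethyl-1,3,2-dioxaphospholane 2-oxide (pinacol phosphonate) | O=[PH]1OC(C)(C)C(C)(C)O1 | starting material
14 | allyl (4E,8E,10R,11E)-10-[(tert-butyldimethylsilyl)oxy]-2-[(methoxycarbonyl)oxy]-4,8-dimethyl-12-(4,4,5,5-tetramethyl-2-oxido-1,3,2-dioxaphospholan-2-yl)dodeca-4,8,11-trienoate | C=CCOC(=O)C(OC(=O)OC)C/C(C)=C/CC/C(C)=C/[C@@H](O[Si](C)(C)C(C)(C)C)/C=C/P1(=O)OC(C)(C)C(C)(C)O1 | intermediate
15 | (4E,8E,10R,11E)-10-[(tert-butyldimethylsilyl)oxy]-2-[(methoxycarbonyl)oxy]-4,8-dimethyl-12-(4,4,5,5-tetramethyl-2-oxido-1,3,2-dioxaphospholan-2-yl)dodeca-4,8,11-trienoic acid | OC(=O)C(OC(=O)OC)C/C(C)=C/CC/C(C)=C/[C@@H](O[Si](C)(C)C(C)(C)C)/C=C/P1(=O)OC(C)(C)C(C)(C)O1 | intermediate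
16 | caesium salt of the C11 carbanion of the ten-membered carbocycle (C7–C8 bond formed; 6α-silyloxy, 8α-methoxycarbonyloxy, lactone not yet closed) | COC(=O)O[C@H]1C/C(C)=C/CC/C(C)=C/[C@@H](O[Si](C)(C)C(C)(C)C)[C@@H]1[CH-]P2(=O)OC(C)(C)C(C)(C)O2.[Cs+] | intermediate
17 | 6α-(tert-butyldimethylsilyloxy)-11-(4,4,5,5-tetramethyl-2-oxido-1,3,2-dioxaphospholan-2-yl)germacra-1(10)E,4E-dien-12,8α-olide (7αH,8βH; C11 epimers) | O=C1O[C@H]2C/C(C)=C/CC/C(C)=C/[C@@H](O[Si](C)(C)C(C)(C)C)[C@@H]2C1P3(=O)OC(C)(C)C(C)(C)O3 | intermediate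
18 | 6α-(tert-butyldimethylsilyloxy)germacra-1(10)E,4E,11(13)-trien-12,8α-olide | C=C1C(=O)O[C@H]2C/C(C)=C/CC/C(C)=C/[C@@H](O[Si](C)(C)C(C)(C)C)[C@H]12 | intermediate
19 | 6α-hydroxygermacra-1(10)E,4E,11(13)-trien-12,8α-olide | C=C1C(=O)O[C@H]2C/C(C)=C/CC/C(C)=C/[C@@H](O)[C@H]12 | intermediate
20 | 4α,5β-epoxy-6α-hydroxygermacra-1(10)E,11(13)-dien-12,8α-olide | C=C1C(=O)O[C@H]2C/C(C)=C/CC[C@@]3(C)O[C@@H]3[C@@H](O)[C@H]12 | intermediate
21 | angelic acid, (Z)-2-methylbut-2-enoic acid | C/C=C(/C)C(=O)O | starting material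
22 | angelic 2,4,6-trichlorobenzoic anhydride | C/C=C(/C)C(=O)OC(=O)c1c(Cl)cc(Cl)cc1Cl | intermediate
23 | 6α-angeloyloxy-4α,5β-epoxygermacra-1(10)E,11(13)-dien-12,8α-olide | C=C1C(=O)O[C@H]2C/C(C)=C/CC[C@@]3(C)O[C@@H]3[C@@H](OC(=O)/C(C)=C\C)[C@H]12 | intermediate
24 | 6α-angeloyloxy-1β,10α;4α,5β-diepoxygermacr-11(13)-en-12,8α-olide (1R,4R,5R,6S,7R,8S,10R) | C=C1C(=O)O[C@H]2C[C@@]3(C)O[C@@H]3CC[C@@]3(C)O[C@@H]3[C@@H](OC(=O)/C(C)=C\C)[C@H]12 | target

**Step count and risks**

Total step count: 17. Longest linear sequence: 17 steps (1 to 24).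

Steps most likely to fail:

Step 12 (Proposed new method). The ten-membered ring closure of the C8 radical may be too slow, so that the radical is lost by hydrogen abstraction from the medium or by intermolecular addition, or the carbanion may be protonated before it acylates. The fallback uses known reactions, with C8 reacting as a ketyl at the aldehyde level and the lactone closed in a separate base step. It sets out from 14: LiBH4 in THF–MeOH should reduce the allyl ester and remove the carbonate to give 1,2-diol F1; NaIO4 should cleave this to β,γ-unsaturated aldehyde F2; samarium diiodide with HMPA and t-BuOH at high dilution (ketyl–alkene reductive cyclisation onto the alkenylphosphonate) should give ten-membered γ-hydroxy phosphonate F3; ClCO2Me and pyridine give methyl carbonate F4; LiN(SiMe3)2 in THF (−78 to 0 °C) should then close the lactone by Dieckmann-type acylation of the phosphonate carbanion, which comes back to the route at 17.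

Step 16. Acylation of the hindered 6α-hydroxyl may be slow, and the activated angelate may isomerise to the (E)-tiglate during the reaction. The fallback builds the (Z)-alkene in place and sets out from 20: esterification with 2-[bis(2,2,2-trifluoroethoxy)phosphoryl]propanoic acid (DCC, DMAP) gives phosphonopropanoate F5, and Still–Gennari olefination with acetaldehyde (KN(SiMe3)2, 18-crown-6, THF, −78 °C) should give the (Z)-2-methylbut-2-enoate, which comes back to the route at 23.

Step 17. Facial selectivity may be poor if the bulky 6-ester shifts the conformer population of the ten-membered ring so that the peracid also attacks the other face of C1=C10. The fallback changes the order of events and sets out from 20: mCPBA epoxidation of the free alcohol, whose conformer population should differ from that of the ester, gives diepoxy alcohol F6, and Yamaguchi angeloylation as in step 16 then comes back to the route at 24.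

Further compounds
F1 | step 12 | (4E,8E,10R,11E)-10-[(tert-butyldimethylsilyl)oxy]-4,8-dimethyl-12-(4,4,5,5-tetramethyl-2-oxido-1,3,2-dioxaphospholan-2-yl)dodeca-4,8,11-triene-1,2-diol | OCC(O)C/C(C)=C/CC/C(C)=C/[C@@H](O[Si](C)(C)C(C)(C)C)/C=C/P1(=O)OC(C)(C)C(C)(C)O1
F2 | step 12 | (3E,7E,9R,10E)-9-[(tert-butyldimethylsilyl)oxy]-3,7-dimethyl-11-(4,4,5,5-tetramethyl-2-oxido-1,3,2-dioxaphospholan-2-yl)undeca-3,7,10-trienal | O=CC/C(C)=C/CC/C(C)=C/[C@@H](O[Si](C)(C)C(C)(C)C)/C=C/P1(=O)OC(C)(C)C(C)(C)O1
F3 | step 12 | ten-membered γ-hydroxy phosphonate: 6α-(tert-butyldimethylsilyloxy)-8α-hydroxy-7β-[(4,4,5,5-tetramethyl-2-oxido-1,3,2-dioxaphospholan-2-yl)methyl]-(E,E)-cyclodeca-1(10),4-diene (germacrane numbering) | O[C@H]1C/C(C)=C/CC/C(C)=C/[C@@H](O[Si](C)(C)C(C)(C)C)[C@@H]1CP2(=O)OC(C)(C)C(C)(C)O2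
F4 | step 12 | methyl carbonate of F3 at O8 | COC(=O)O[C@H]1C/C(C)=C/CC/C(C)=C/[C@@H](O[Si](C)(C)C(C)(C)C)[C@@H]1CP2(=O)OC(C)(C)C(C)(C)O2
F5 | step 16 | 6α-{2-[bis(2,2,2-trifluoroethoxy)phosphoryl]propanoyloxy}-4α,5β-epoxygermacra-1(10)E,11(13)-dien-12,8α-olide | C=C1C(=O)O[C@H]2C/C(C)=C/CC[C@@]3(C)O[C@@H]3[C@@H](OC(=O)C(C)P(=O)(OCC(F)(F)F)OCC(F)(F)F)[C@H]12
F6 | step 17 | 1β,10α;4α,5β-diepoxy-6α-hydroxygermacr-11(13)-en-12,8α-olide | C=C1C(=O)O[C@H]2C[C@@]3(C)O[C@@H]3CC[C@@]3(C)O[C@@H]3[C@@H](O)[C@H]12
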